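**Assumption:** the target has no stereocentre or other stereogenic element, so it is achiral and no stereocontrol is needed.

## Retrosynthetic overview

1. Target 10 ⇐ aldehyde depside 9: the salicylic acid is carried as its aldehyde and oxidised last, so no carboxyl protecting group is needed.
2. 9 ⇐ aryl iodide 7 + aryl formate 4: the depside is cut at the aryl–C(=O) carbon–carbon bond, not at the ester C–O bond. The formate C–H serves as an aryloxycarbonyl anion (acyl-anion-type) equivalent, so a normally electrophilic carbonyl carbon is joined to the electrophilic C–I carbon under Pd catalysis.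
3. 4 ⇐ olivetol 1 (C-formylation, then selective O-formylation); 7 ⇐ divarin 5 (O-methylation, then iodination).
4. No ring is formed: both benzene rings are bought with their alkyl chains in place.

## Route

**Step 1**
Reactants: 1 olivetol (5-pentylbenzene-1,3-diol)
Product: 3 2,4-dihydroxy-6-pentylbenzaldehyde, via iminium chloride 2 (not isolated)
Conditions: POCl3 (1.2 equiv), DMF, MeCN, 0 °C → rt; then H2O, 50 °C
Reagents that add atoms: N,N-dimethylformamide CN(C)C=O; phosphoryl chloride O=P(Cl)(Cl)Cl (chloride counter-ion of 2 only); water O
Why: Vilsmeier–Haack formylation, in which the chloroiminium ion attacks the position para to one OH and ortho to the other (the two such positions are equivalent) in preference to the crowded position between the hydroxyls, and the iminium salt 2 is hydrolysed to the aldehyde on aqueous work-up; no stereocentre is formed.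

**Step 2**
Reactants: 3 2,4-dihydroxy-6-pentylbenzaldehyde
Product: 4 4-formyl-3-hydroxy-5-pentylphenyl formate
Conditions: HCO2H (1.2 equiv), DCC (1.2 equiv), CH2Cl2, 0 °C → rt; filter, use directly
Reagents that add atoms: formic acid O=CO
Why: carbodiimide-mediated O-formylation (Steglich-type acylation through the O-formylisourea), selective for the 4-OH because it is the more acidic, unhindered hydroxyl while the 2-OH is tied up in a hydrogen bond to the aldehyde; no stereocentre is formed.

**Step 3**
Reactants: 5 divarin (5-propylbenzene-1,3-diol)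
Product: 6 1,3-dimethoxy-5-propylbenzene
Conditions: MeI (2.5 equiv), K2CO3 (3 equiv), acetone, reflux
Reagents that add atoms: iodomethane CI
Why: Williamson ether synthesis on both phenoxides, which under carbonate in acetone alkylate on oxygen rather than carbon; no stereocentre is formed.

**Step 4**
Reactants: 6 1,3-dimethoxy-5-propylbenzene
Product: 7 2-iodo-1,5-dimethoxy-3-propylbenzene
Conditions: NIS (1.0 equiv), TFA (cat.), MeCN, 0 °C → rt
Reagents that add atoms: N-iodosuccinimide O=C1CCC(=O)N1I
Why: electrophilic aromatic iodination, directed para to one OMe and ortho to the other (next to the propyl group) rather than between the two methoxy groups, as is usual for 3,5-dialkoxy-alkylbenzenes; no stereocentre is formed.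

**Step 5**
Reactants: 4 4-formyl-3-hydroxy-5-pentylphenyl formate (1.3 equiv); 7 2-iodo-1,5-dimethoxy-3-propylbenzene (1.0 equiv)
Product: 9 4-formyl-3-hydroxy-5-pentylphenyl 2,4-dimethoxy-6-propylbenzoate, via aldehyde-phenol 3 (not isolated), via carbon monoxide 8 (not isolated)
Conditions: Pd(OAc)2 (5 mol%), P(t-Bu)3·HBF4 (20 mol%), Et3N (2.5 equiv), MeCN, 80 °C, sealed tube
Reagents that add atoms: none
Why: palladium-catalysed aryloxycarbonylation of an aryl halide with an aryl formate (CO-free carbonylative coupling), in which the formate C–H of 4 acts as a latent aryloxycarbonyl anion so that its normally electrophilic carbonyl carbon is joined to the electrophilic C–I carbon of 7: Et3N unmasks it as CO 8 plus the phenoxide of 3, Pd(0) adds to the C–I bond, CO inserts, and the more acidic, non-chelated 4-O-phenoxide closes the hindered ester; no stereocentre is formed.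

**Step 6**
Reactants: 9 4-formyl-3-hydroxy-5-pentylphenyl 2,4-dimethoxy-6-propylbenzoate
Product: 10 4-[(2,4-dimethoxy-6-propylbenzoyl)oxy]-2-hydroxy-6-pentylbenzoic acid
Conditions: NaClO2 (3 equiv), NaH2PO4 (3 equiv), 2-methylbut-2-ene (20 equiv), t-BuOH/THF/H2O, 0 °C → rt
Reagents that add atoms: sodium chlorite [Na+].[O-]Cl=O
Why: Pinnick (Lindgren) oxidation, in which chlorous acid converts the salicylaldehyde to the acid at pH 3–4 where the hindered 2,6-disubstituted aryl ester is not hydrolysed, and the alkene scavenges HOCl before it can chlorinate either electron-rich ring; no stereocentre is formed.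

## Compound list

1 | olivetol (5-pentylbenzene-1,3-diol) | CCCCCc1cc(O)cc(O)c1 | starting material
2 | (2,4-dihydroxy-6-pentylbenzylidene)dimethyliminium chloride | CCCCCc1cc(O)cc(O)c1C=[N+](C)C.[Cl-] | intermediate
3 | 2,4-dihydroxy-6-pentylbenzaldehyde | CCCCCc1cc(O)cc(O)c1C=O | intermediate
4 | 4-formyl-3-hydroxy-5-pentylphenyl formate | CCCCCc1cc(OC=O)cc(O)c1C=O | intermediate
5 | divarin (5-propylbenzene-1,3-diol) | CCCc1cc(O)cc(O)c1 | starting material
6 | 1,3-dimethoxy-5-propylbenzene | CCCc1cc(OC)cc(OC)c1 | intermediate
7 | 2-iodo-1,5-dimethoxy-3-propylbenzene | CCCc1cc(OC)cc(OC)c1I | intermediate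
8 | carbon monoxide | [C-]#[O+] | intermediate
9 | 4-formyl-3-hydroxy-5-pentylphenyl 2,4-dimethoxy-6-propylbenzoate | CCCCCc1cc(OC(=O)c2c(CCC)cc(OC)cc2OC)cc(O)c1C=O | intermediate
10 | 4-[(2,4-dimethoxy-6-propylbenzoyl)oxy]-2-hydroxy-6-pentylbenzoic acid | CCCCCc1cc(OC(=O)c2c(CCC)cc(OC)cc2OC)cc(O)c1C(=O)O | target

## Summary

Total step count: 6. Longest linear sequence: 4 steps (1 → 3 → 4 → 9 → 10; the branch 5 → 6 → 7 → 9 → 10 is equally long).

**Three steps most likely to fail**

Step 5 (key coupling). The iodide is electron-rich and flanked by two ortho substituents, and the formate supplies only about one equivalent of CO, so oxidative addition, CO capture and ester closure may all be slow and deiodination may compete. Fallback: set out from 7 and make the carboxyl carbon and the ester bond separately. Iodine–lithium exchange (n-BuLi, THF, −78 °C) gives (2,4-dimethoxy-6-propylphenyl)lithium F1, which is quenched with CO2 and acidified to 2,4-dimethoxy-6-propylbenzoic acid F2. Trifluoroacetic anhydride in toluene converts this to 2,4-dimethoxy-6-propylbenzoic trifluoroacetic anhydride F3, which acylates the free 4-OH of phenol 3 and so comes back to the route at 9.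

Step 6 (final oxidation). The hydrogen-bonded salicylaldehyde may oxidise slowly, and HOCl may chlorinate the phenolic or the dimethoxy ring despite the scavenger. Fallback: set out from 1 and carry the acid as a benzyl ester instead of an aldehyde. Olivetol is carboxylated with methyl magnesium carbonate (DMF, 120 °C, then HCl) to olivetolic acid F4, and BnBr/KHCO3 in DMF gives benzyl 2,4-dihydroxy-6-pentylbenzoate F5. HCO2H/DCC then gives benzyl 4-(formyloxy)-2-hydroxy-6-pentylbenzoate F6, which is coupled with 7 under the step 5 conditions (through F5 and 8 formed in the flask) to benzyl 4-[(2,4-dimethoxy-6-propylbenzoyl)oxy]-2-hydroxy-6-pentylbenzoate F7. Hydrogenolysis (H2, Pd/C, EtOAc) comes back to the route at 10.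

Step 2 (aryl formate). Formate 4 is an activated, moisture-sensitive ester that may hydrolyse on isolation, and some bis-formylation is possible. Fallback: set out from 3 and leave out the formate carrier altogether. Phenol 3, iodide 7 and Et3N are heated with the same Pd catalyst under a balloon of CO gas, so that the aroyl-palladium species is captured directly by the 4-O-phenoxide; this comes back to the route at 9 and makes no new compound.

## Further compounds

F1 | step 5 | (2,4-dimethoxy-6-propylphenyl)lithium | [Li]c1c(CCC)cc(OC)cc1OC
F2 | step 5 | 2,4-dimethoxy-6-propylbenzoic acid | CCCc1cc(OC)cc(OC)c1C(=O)O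
F3 | step 5 | 2,4-dimethoxy-6-propylbenzoic trifluoroacetic anhydride | CCCc1cc(OC)cc(OC)c1C(=O)OC(=O)C(F)(F)F
F4 | step 6 | olivetolic acid (2,4-dihydroxy-6-pentylbenzoic acid) | CCCCCc1cc(O)cc(O)c1C(=O)O
F5 | step 6 | benzyl 2,4-dihydroxy-6-pentylbenzoate | CCCCCc1cc(O)cc(O)c1C(=O)OCc1ccccc1
F6 | step 6 | benzyl 4-(formyloxy)-2-hydroxy-6-pentylbenzoate | CCCCCc1cc(OC=O)cc(O)c1C(=O)OCc1ccccc1
F7 | step 6 | benzyl 4-[(2,4-dimethoxy-6-propylbenzoyl)oxy]-2-hydroxy-6-pentylbenzoate | CCCCCc1cc(OC(=O)c2c(CCC)cc(OC)cc2OC)cc(O)c1C(=O)OCc1ccccc1
F0 | step 2 | none | none
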